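**Plan**
- Retrosynthesis: remove the three allyl groups of ring B and the C3 formyl group of ring A; open ring A at C1–C6 (retro-aldol) to a benzyl 3,5,7-trioxooctanoate; cut the benzylic O–C(=O) bond into an acylketene and a ring-B benzylic alcohol.
- Enabling feature: in ring A the ester-bearing C1, the oxygens on C2 and C4 and the methyl on C6 are the folded form of a 3,5,7-trioxooctanoate, so the crowded, di-ortho-substituted aryl ester can be made on an open chain before ring A exists.
- Ring B first: symmetric 3,5-dihydroxy-4-methylbenzoic acid is allylated, reduced, brominated and carboxylated to a phthalide, which is opened to the allyl ester alcohol.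
- The C8 chain comes from 2,2,6-trimethyl-4H-1,3-dioxin-4-one by two C-acylations; thermolysis joins it to the ring-B alcohol, aldol aromatization closes ring A, then C3 formylation and zerovalent-palladium deallylation finish the synthesis.
- Stereochemistry: the target has no stereocentre; the two transient centres of the aldol adduct vanish on aromatization.

Key step: step 9

Remark: both starting materials are taken as commercial; the symmetric acid 1 is chosen because its two free ring positions are equivalent, so the ring-B functionalization raises no regiochemical question.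

**Step 1**
Reactants: 1 3,5-dihydroxy-4-methylbenzoic acid
Product: 2 allyl 3,5-bis(allyloxy)-4-methylbenzoate
Conditions: allyl bromide (3.5 equiv), K2CO3, DMF, 60 °C
Reagents that add atoms: allyl bromide, C=CCBr
Why: Williamson etherification and carboxylate O-alkylation run together under K2CO3 in DMF and cap both phenols and the acid as allyl groups that a single zerovalent-palladium step can remove at the end.

**Step 2**
Reactants: 2 allyl 3,5-bis(allyloxy)-4-methylbenzoate
Product: 3 [3,5-bis(allyloxy)-4-methylphenyl]methanol
Conditions: LiAlH4, THF, 0 °C; then H2O, 15% aq. NaOH, H2O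
Reagents that add atoms: none
Why: LiAlH4 ester reduction should give the benzylic alcohol and leave the aryl allyl ethers untouched.

**Step 3**
Reactants: 3 [3,5-bis(allyloxy)-4-methylphenyl]methanol
Product: 4 [3,5-bis(allyloxy)-2-bromo-4-methylphenyl]methanol
Conditions: NBS (1.0 equiv), MeCN, 0 °C, dark
Reagents that add atoms: N-bromosuccinimide, O=C1CCC(=O)N1Br
Why: Electrophilic aromatic bromination should occur at C2, ortho to one allyloxy group and para to the other, and because C2 and C6 are equivalent only one monobromide can form.

**Step 4**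
Reactants: 4 [3,5-bis(allyloxy)-2-bromo-4-methylphenyl]methanol
Product: 7 5,7-bis(allyloxy)-6-methyl-2-benzofuran-1(3H)-one (5,7-bis(allyloxy)-6-methylphthalide), via aryllithium alkoxide 5 (not isolated), via hydroxy acid 6 (not isolated)
Conditions: n-BuLi (2.2 equiv), THF, −78 °C; CO2 (gas), −78 °C to rt; 2 M aq. HCl, rt to 40 °C
Reagents that add atoms: carbon dioxide, O=C=O
Why: Deprotonation of the alcohol and bromine–lithium exchange at −78 °C give an aryllithium that CO2 carboxylates before it can add to the neighbouring allyl group, and acidification lactonizes the hydroxy acid to the phthalide (halogen–metal exchange, carboxylation, lactonization).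

**Step 5**
Reactants: 7 5,7-bis(allyloxy)-6-methylphthalide
Product: 9 allyl 2,4-bis(allyloxy)-6-(hydroxymethyl)-3-methylbenzoate, via potassium carboxylate 8 (not isolated)
Conditions: KOH (1.0 equiv), MeOH/H2O, 65 °C; evaporate to dryness; allyl bromide, DMF, rt; product kept cold and used promptly
Reagents that add atoms: potassium hydroxide, [K+].[OH-]; allyl bromide, C=CCBr
Why: Saponification of the lactone followed by SN2 O-alkylation of the carboxylate salt is the established way from phthalides to 2-(hydroxymethyl)benzoate esters, and with no excess base or acid present the hydroxy ester should not close back.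

**Step 6**
Reactants: 10 2,2,6-trimethyl-4H-1,3-dioxin-4-one
Product: 12 2,2-dimethyl-6-(2-oxopropyl)-4H-1,3-dioxin-4-one, via lithium dienolate 11 (not isolated)
Conditions: LiN(SiMe3)2, THF, −78 °C; AcCl (0.5 equiv), −78 °C; 1 M aq. HCl, 0 °C
Reagents that add atoms: acetyl chloride, CC(Cl)=O
Why: γ-Deprotonation gives a vinylogous ester dienolate that is C-acylated at the exocyclic carbon (Claisen-type acylation), the excess enolate absorbing the more acidic keto-dioxinone as it forms.

**Step 7**
Reactants: 12 2,2-dimethyl-6-(2-oxopropyl)-4H-1,3-dioxin-4-one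
Product: 14 6-(2,4-dioxopentyl)-2,2-dimethyl-4H-1,3-dioxin-4-one, via dilithium dianion 13 (not isolated)
Conditions: LiN(i-Pr)2 (2.2 equiv), THF, −78 °C; MeC(O)N(OMe)Me, −78 to −40 °C; 1 M aq. HCl, 0 °C
Reagents that add atoms: N-methoxy-N-methylacetamide, CON(C)C(C)=O
Why: In the dianion the terminal, less stabilized carbanion is the more nucleophilic site and is acylated by the Weinreb amide (acylation of a 1,3-dicarbonyl dianion), whose chelated tetrahedral intermediate prevents over-addition.

**Step 8**
Reactants: 14 6-(2,4-dioxopentyl)-2,2-dimethyl-4H-1,3-dioxin-4-one; 9 allyl 2,4-bis(allyloxy)-6-(hydroxymethyl)-3-methylbenzoate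
Product: 16 [2-(allyloxycarbonyl)-3,5-bis(allyloxy)-4-methylphenyl]methyl 3,5,7-trioxooctanoate (keto–enol mixture, used crude), via acylketene 15 (not isolated)
Conditions: toluene, 110 °C, 1–2 h (14 in slight excess)
Reagents that add atoms: none
Why: Retro-hetero-Diels–Alder loss of acetone at 110 °C releases an acylketene that the primary benzylic alcohol should capture faster than it lactonizes onto its hindered neighbouring ester, so the ester bond is made on an unhindered open chain (dioxinone thermolysis and ketene trapping).

**Step 9**
Reactants: 16 [2-(allyloxycarbonyl)-3,5-bis(allyloxy)-4-methylphenyl]methyl 3,5,7-trioxooctanoate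
Product: 18 [2-(allyloxycarbonyl)-3,5-bis(allyloxy)-4-methylphenyl]methyl 2,4-dihydroxy-6-methylbenzoate (the ring-B benzyl orsellinate), via aldol adduct 17 (not isolated)
Conditions: Cs2CO3, i-PrOH/CH2Cl2, 0 °C to rt; then HCl in i-PrOH to pH 2, rt
Reagents that add atoms: none
Why: Cs2CO3 deprotonates the most acidic methylene, C2 between the ester and the C3 ketone, and this enolate adds to the C7 methyl ketone to forge the C1–C6 bond of ring A (intramolecular aldol addition giving 17), after which acid dehydrates the tertiary alcohol and the two remaining ring ketones tautomerize to the phenols. The closest known reaction type is the biomimetic aldol aromatization of 3,5,7-triketo esters, unmasked from diketo-dioxinones, to resorcylate esters. Ring A closes in a 6-(enolendo)-exo-trig mode. No stereocentre remains, since the two centres of 17 are erased on aromatization. The step needs C-cyclization (C2 to C7) to win over O-cyclization of the C5 enolate onto the ester (pyranone formation) and over Claisen-type closure; a carbonate base at or below room temperature, the poor leaving ability of the primary benzylic alkoxide and withholding the acid until the carbocycle has formed should secure this. Ring B carries no free hydroxyl, so its allyl ester and ethers are spectators.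

**Step 10**
Reactants: 18 [2-(allyloxycarbonyl)-3,5-bis(allyloxy)-4-methylphenyl]methyl 2,4-dihydroxy-6-methylbenzoate
Product: 20 [2-(allyloxycarbonyl)-3,5-bis(allyloxy)-4-methylphenyl]methyl 3-formyl-2,4-dihydroxy-6-methylbenzoate, via hydroxymethyl intermediate 19 (not isolated)
Conditions: MgCl2 (anhydrous), Et3N, (CH2O)n, MeCN, 80 °C; then 1 M aq. HCl
Reagents that add atoms: formaldehyde (as paraformaldehyde), C=O
Why: Magnesium phenoxide-directed ortho-formylation (hydroxymethylation, then Oppenauer-type hydride transfer to a second formaldehyde) acts only on the free phenols of ring A, and C3, which is ortho to both phenols and favoured by the bond fixation of the chelated salicylate, should react in preference to C5, which is crowded by the C6 methyl.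

**Step 11**
Reactants: 20 [2-(allyloxycarbonyl)-3,5-bis(allyloxy)-4-methylphenyl]methyl 3-formyl-2,4-dihydroxy-6-methylbenzoate
Product: 21 alectorialic acid
Conditions: Pd(PPh3)4 (10 mol %), 4-MeC6H4SO2Na (4 equiv), THF/MeOH, rt; then dilute aq. HCl
Reagents that add atoms: none
Why: Zerovalent palladium ionizes the two aryl allyl ethers and the allyl ester to π-allyl complexes that the sulfinate traps irreversibly as allyl p-tolyl sulfone (Tsuji–Trost deallylation), a non-reducing, amine-free release that should leave the aldehyde and the benzylic ester intact.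

**Compound list**
1 | 3,5-dihydroxy-4-methylbenzoic acid | Cc1c(O)cc(cc1O)C(=O)O | starting material
2 | allyl 3,5-bis(allyloxy)-4-methylbenzoate | Cc1c(OCC=C)cc(cc1OCC=C)C(=O)OCC=C | intermediate
3 | [3,5-bis(allyloxy)-4-methylphenyl]methanol | Cc1c(OCC=C)cc(CO)cc1OCC=C | intermediate
4 | [3,5-bis(allyloxy)-2-bromo-4-methylphenyl]methanol | Cc1c(OCC=C)cc(CO)c(Br)c1OCC=C | intermediate
5 | lithium [3,5-bis(allyloxy)-2-lithio-4-methylphenyl]methanolate (aryllithium alkoxide, not isolated) | Cc1c(OCC=C)cc(CO[Li])c([Li])c1OCC=C | intermediate
6 | 2,4-bis(allyloxy)-6-(hydroxymethyl)-3-methylbenzoic acid (hydroxy acid, not isolated) | Cc1c(OCC=C)cc(CO)c(C(=O)O)c1OCC=C | intermediate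
7 | 5,7-bis(allyloxy)-6-methyl-2-benzofuran-1(3H)-one | Cc1c(OCC=C)cc2COC(=O)c2c1OCC=C | intermediate
8 | potassium 2,4-bis(allyloxy)-6-(hydroxymethyl)-3-methylbenzoate (not isolated) | Cc1c(OCC=C)cc(CO)c(C(=O)[O-])c1OCC=C.[K+] | intermediate
9 | allyl 2,4-bis(allyloxy)-6-(hydroxymethyl)-3-methylbenzoate | Cc1c(OCC=C)cc(CO)c(C(=O)OCC=C)c1OCC=C | intermediate
10 | 2,2,6-trimethyl-4H-1,3-dioxin-4-one | CC1=CC(=O)OC(C)(C)O1 | starting material
11 | lithium 2,2-dimethyl-6-methylidene-6H-1,3-dioxin-4-olate (lithium dienolate, not isolated) | C=C1C=C(O[Li])OC(C)(C)O1 | intermediate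
12 | 2,2-dimethyl-6-(2-oxopropyl)-4H-1,3-dioxin-4-one | CC(=O)CC1=CC(=O)OC(C)(C)O1 | intermediate
13 | dilithium dianion of 12, drawn as its bis-enolate (not isolated) | C=C(O[Li])C=C1C=C(O[Li])OC(C)(C)O1 | intermediate
14 | 6-(2,4-dioxopentyl)-2,2-dimethyl-4H-1,3-dioxin-4-one | CC(=O)CC(=O)CC1=CC(=O)OC(C)(C)O1 | intermediate
15 | 3,5,7-trioxooct-1-en-1-one (acylketene, not isolated) | CC(=O)CC(=O)CC(=O)C=C=O | intermediate
16 | [2-(allyloxycarbonyl)-3,5-bis(allyloxy)-4-methylphenyl]methyl 3,5,7-trioxooctanoate | CC(=O)CC(=O)CC(=O)CC(=O)OCc1cc(OCC=C)c(C)c(OCC=C)c1C(=O)OCC=C | intermediate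
17 | [2-(allyloxycarbonyl)-3,5-bis(allyloxy)-4-methylphenyl]methyl 2-hydroxy-2-methyl-4,6-dioxocyclohexane-1-carboxylate (aldol adduct, diastereomer mixture, not isolated) | CC1(O)CC(=O)CC(=O)C1C(=O)OCc1cc(OCC=C)c(C)c(OCC=C)c1C(=O)OCC=C | intermediate
18 | [2-(allyloxycarbonyl)-3,5-bis(allyloxy)-4-methylphenyl]methyl 2,4-dihydroxy-6-methylbenzoate | Cc1cc(O)cc(O)c1C(=O)OCc1cc(OCC=C)c(C)c(OCC=C)c1C(=O)OCC=C | intermediate
19 | [2-(allyloxycarbonyl)-3,5-bis(allyloxy)-4-methylphenyl]methyl 2,4-dihydroxy-3-(hydroxymethyl)-6-methylbenzoate (not isolated in step 10) | Cc1cc(O)c(CO)c(O)c1C(=O)OCc1cc(OCC=C)c(C)c(OCC=C)c1C(=O)OCC=C | intermediate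
20 | [2-(allyloxycarbonyl)-3,5-bis(allyloxy)-4-methylphenyl]methyl 3-formyl-2,4-dihydroxy-6-methylbenzoate | Cc1cc(O)c(C=O)c(O)c1C(=O)OCc1cc(OCC=C)c(C)c(OCC=C)c1C(=O)OCC=C | intermediate
21 | alectorialic acid, 6-{[(3-formyl-2,4-dihydroxy-6-methylbenzoyl)oxy]methyl}-2,4-dihydroxy-3-methylbenzoic acid | Cc1cc(O)c(C=O)c(O)c1C(=O)OCc1cc(O)c(C)c(O)c1C(=O)O | target

**Step count**
Total: 11 steps. Longest linear sequence: 9 steps (steps 1–5 and 8–11); the dioxinone branch (steps 6 and 7) joins at step 8.

**Steps most likely to fail**

Step 8. At the 110 °C needed to unmask the ketene, intramolecular transesterification of the hydroxy ester (closure back to the phthalide with loss of allyl alcohol) or cyclization of the acylketene onto its own enol oxygen may outrun intermolecular capture. The fallback sets out from 14 and 9 and comes back at 16. Compound 14 is heated in toluene with 2-methylpropane-2-thiol, which cannot lactonize, to give S-tert-butyl 3,5,7-trioxooctanethioate F1. The acyl group of F1 is then passed to alcohol 9 at room temperature with AgO2CCF3 and Na2HPO4 in THF (silver-promoted thioester-to-ester exchange), so the hydroxy ester is never heated. Any phthalide 7 formed in the main route can be returned to step 5.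

Step 10. Formaldehyde may be delivered to C5 as well as C3, or the hydroxymethyl stage may condense with a second arene or be formylated twice. The fallback sets out from 18 and comes back at 20. Compound 18 is heated with PhB(OH)2, paraformaldehyde and catalytic propionic acid in toluene with removal of water. This should tie one ortho-hydroxymethyl group into the cyclic boronate [2-(allyloxycarbonyl)-3,5-bis(allyloxy)-4-methylphenyl]methyl 5-hydroxy-7-methyl-2-phenyl-4H-1,3,2-benzodioxaborinine-6-carboxylate F2, which stops the reaction at the alcohol level. Exchange with propane-1,3-diol releases the salicyl alcohol 19, which can be purified from any isomer, and MnO2 in CH2Cl2 oxidizes it to 20.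

Step 9. O-cyclization of the C5 enolate onto the ester (pyranone formation with expulsion of the ring-B alkoxide, which would then lactonize irreversibly) or retro-Claisen cleavage may compete with the C2-to-C7 aldol closure. The fallback sets out from 14 and 9 and comes back at 18. The same aldol aromatization is run on the dioxinone itself, where no alkoxide can leave: 14 with Et3N in CH2Cl2 should give 7-hydroxy-2,2,5-trimethyl-4H-1,3-benzodioxin-4-one F3. Aqueous KOH in THF then opens F3 to orsellinic acid F4, isolated by cold acidification. Alcohol 9 is converted with CBr4 and PPh3 in CH2Cl2 at 0 °C into allyl 2,4-bis(allyloxy)-6-(bromomethyl)-3-methylbenzoate F5. KHCO3 in DMF at room temperature then alkylates the carboxylate of F4 with F5, selectively over the phenols, to give 18; carboxylate O-alkylation is not subject to the steric problem of acylating with a hindered acid.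

**Further compounds**
F1 | step 8 | S-tert-butyl 3,5,7-trioxooctanethioate | CC(=O)CC(=O)CC(=O)CC(=O)SC(C)(C)C
F2 | step 10 | [2-(allyloxycarbonyl)-3,5-bis(allyloxy)-4-methylphenyl]methyl 5-hydroxy-7-methyl-2-phenyl-4H-1,3,2-benzodioxaborinine-6-carboxylate | Cc1cc2OB(c3ccccc3)OCc2c(O)c1C(=O)OCc1cc(OCC=C)c(C)c(OCC=C)c1C(=O)OCC=C
F3 | step 9 | 7-hydroxy-2,2,5-trimethyl-4H-1,3-benzodioxin-4-one | Cc1cc(O)cc2OC(C)(C)OC(=O)c12
F4 | step 9 | orsellinic acid (2,4-dihydroxy-6-methylbenzoic acid) | Cc1cc(O)cc(O)c1C(=O)O
F5 | step 9 | allyl 2,4-bis(allyloxy)-6-(bromomethyl)-3-methylbenzoate | Cc1c(OCC=C)cc(CBr)c(C(=O)OCC=C)c1OCC=C
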